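**Retrosynthetic overview**

1. The strategy rests on ring A: the chain C9–C10(C14)–C1–C2–C3–C4(C15)–C5–C6 is a geraniol skeleton, the equatorial 1-OH beside quaternary C10 is what remains of a 1,10-oxirane, and the equatorial 4-OH lying peri to the equatorial 6-O-angelate (O4–C4–C5–C6–O6) is what remains of a six-membered acyloxonium ring.
2. Ring B is opened last at C7–C8: an intramolecular allylboration of a 2-methoxycarbonyl allylboronate (C13–C11=C7) onto a C8 aldehyde, with C13 brought in by Negishi coupling onto an α-iodo enoate made from a C7≡C11 alkynoate.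
3. Ring A is opened at C5–C10 and C4–O together: an acyclic (1R,10R)-epoxy (6R)-angelate cyclises under Lewis acid, the angelate carbonyl oxygen ending the cation–olefin cyclisation.
4. The acyclic precursor comes from geranyl acetate (C9 oxidation, C8 by Wittig methylenation and hydroboration, Shi epoxidation), methyl propiolate (C7, C11, C12, by asymmetric alkynylation) and angelic acid.
5. Ring order: the temporary C1,C10 oxirane, then carbocycle A together with the transient 1,3-dioxan-2-ylium ring, then carbocycle B.

Key step: step 11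

Remark (assumption): atom labels are eudesmane numbers and β is the face of the C14 methyl group; (S,S)-ProPhenol is written in step 9 on the assumption that it gives the 6R carbinol with this enal, and its mirror image would be used if a trial on a model enal showed the opposite sense.

**Route**

Step 1
Reactants: 1 geranyl acetate
Product: 2 (2E,6E)-8-hydroxygeranyl acetate
Conditions: SeO2 (cat.), t-BuOOH, salicylic acid (cat.), CH2Cl2, rt
Reagents that add atoms: tert-butyl hydroperoxide CC(C)(C)OO (terminal oxidant), selenium dioxide O=[Se]=O (oxygen relay)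
Why: Catalytic SeO2 allylic oxidation (ene reaction, then [2,3]-sigmatropic shift) should hydroxylate only the E-methyl group of the terminal trisubstituted alkene, which becomes C9; any enal formed converges in step 2.

Step 2
Reactants: 2 (2E,6E)-8-hydroxygeranyl acetate
Product: 3 (2E,6E)-8-oxogeranyl acetate
Conditions: MnO2, CH2Cl2, rt
Reagents that add atoms: none
Why: MnO2 oxidation is selective for allylic alcohols and should give the E enal without touching the acetate.

Step 3
Reactants: 3 (2E,6E)-8-oxogeranyl acetate; 4 methyltriphenylphosphonium bromide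
Product: 6 (2E,6E)-3,7-dimethylnona-2,6,8-trien-1-yl acetate, via methylenetriphenylphosphorane 5 (not isolated)
Conditions: KOt-Bu, THF, 0 °C; then 3, −78 to 0 °C
Reagents that add atoms: none
Why: Wittig methylenation of the aldehyde by the non-stabilised ylide is faster at low temperature than attack on the acetate and adds C8 as the end of a conjugated diene.

Step 4
Reactants: 6 triene acetate
Product: 8 (2E,6E)-9-hydroxy-3,7-dimethylnona-2,6-dien-1-yl acetate, via B-alkyl-9-BBN adduct 7 (not isolated)
Conditions: 9-BBN, THF, 0 °C to rt; then NaBO3·4H2O, H2O, rt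
Reagents that add atoms: sodium perborate [Na+].[O-]OB=O
Why: Hydroboration with 9-BBN should take only the monosubstituted diene terminus (boron on C8), both trisubstituted alkenes being too hindered, and perborate oxidises the C–B bond without cleaving the acetate.

Step 5
Reactants: 8 homoallylic alcohol
Product: 9 C8 tert-butyldimethylsilyl ether of 8
Conditions: TBSCl, imidazole, CH2Cl2, 0 °C to rt
Reagents that add atoms: tert-butyldimethylsilyl chloride CC(C)(C)[Si](C)(C)Cl
Why: Standard silylation of the primary alcohol; the silyl ether keeps O8 out of the later epoxide opening.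

Step 6
Reactants: 9 diene silyl ether acetate
Product: 10 (1R,10R)-epoxy acetate
Conditions: D-fructose-derived Shi ketone (0.3 equiv), KHSO5 (as 2KHSO5·KHSO4·K2SO4), K2CO3, Bu4NHSO4 (cat.), Na2B4O7 buffer, MeCN/CH2(OMe)2/H2O, 0 °C
Reagents that add atoms: potassium peroxymonosulfate [K+].[O-]S(=O)(=O)OO (oxygen relayed through the ketone-derived dioxirane)
Why: Shi asymmetric epoxidation: the chiral dioxirane should attack the electron-richer C1=C10 alkene through the spiro transition state and set C1 and C10 as R,R, while the C4=C5 alkene is deactivated by its allylic acetate.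

Step 7
Reactants: 10 (1R,10R)-epoxy acetate
Product: 11 epoxy allylic alcohol
Conditions: K2CO3, MeOH, 0 °C to rt
Reagents that add atoms: none
Why: Base-catalysed transesterification frees the allylic alcohol and leaves the oxirane and the silyl ether intact.

Step 8
Reactants: 11 epoxy allylic alcohol
Product: 12 epoxy enal (C6 aldehyde)
Conditions: MnO2, CH2Cl2, rt
Reagents that add atoms: none
Why: Neutral MnO2 oxidation of the allylic alcohol should give the E enal without opening the epoxide.

Step 9
Reactants: 12 epoxy enal; 13 methyl propiolate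
Product: 15 (6R)-propargylic alcohol, via methylzinc acetylide 14 (not isolated)
Conditions: Me2Zn, (S,S)-ProPhenol (20 mol %), Ph3P=O (40 mol %), toluene, 0 to 4 °C; aq NH4Cl
Reagents that add atoms: none
Why: Dinuclear zinc ProPhenol-catalysed alkynylation of an enal by the zinc acetylide of methyl propiolate; the ligand, not the remote epoxide, chooses the aldehyde face and sets C6 as R while bringing in C7, C11 and C12.

Step 10
Reactants: 15 (6R)-propargylic alcohol; 16 angelic acid
Product: 18 acyclic epoxy angelate, via mixed anhydride 17 (not isolated)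
Conditions: 16, 2,4,6-trichlorobenzoyl chloride, Et3N (1.0 equiv), toluene, rt, filter; then 15, toluene, 60 °C
Reagents that add atoms: none
Why: Yamaguchi esterification through the preformed mixed anhydride without a nucleophilic amine catalyst, conditions under which the Z acyl group is transferred without isomerisation and the propargylic alkynoate is not exposed to free base.

Step 11
Reactants: 18 acyclic epoxy angelate
Product: 21 ring A diol 6-O-angelate, via dioxanylium ion 19 (not isolated), via hemiorthoester 20 (not isolated)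
Conditions: MeAlCl2 (2 equiv), CH2Cl2, −78 °C; then sat. aq NaHCO3, −78 °C to rt (PPTS cat., CH2Cl2, if any 4-O-ester remains)
Reagents that add atoms: water O
Why: Proposed new method: MeAlCl2 activates the oxirane, C5 of the E alkene attacks tertiary C10 from the rear through a chair (inversion at C10, C1–O untouched), and the C4 cation is taken anti by the carbonyl oxygen of the C6 angelate to give a 1,3-dioxan-2-ylium ion, which bicarbonate water opens through the hemiorthoester to the free 4-OH and the more stable secondary 6-O-angelate. The closest known reactions are Lewis-acid cyclisations of 6,7-epoxygeranyl esters to hydroxycyclogeranyl esters, epoxide-opening cascades ended by a carbonate or ester carbonyl oxygen, and hydrolysis of acyloxonium ions to hydroxy esters. Ring A closes 6-endo with respect to both oxirane and alkene, and the transient ring (O4, acyl carbon, O6, C6, C5, C4) closes 6-endo at the distal alkene carbon as a chair trans-fused to ring A. C1 is carried over from the epoxide, C10 is set by inversion on it, and C5 and C4 by anti addition across the E alkene in the chair fold (C6 and O4 equatorial, C14 and C15 axial), the 6R centre holding its alkynyl group equatorial in the dioxanylium chair so that the carbonyl oxygen sits on the C4 face opposite the new C5–C10 bond. The step needs capture at C4 to outrun proton loss, attack by the C1 alkoxide and ionisation at C6; the carbonyl oxygen is held in reach of C4, the electron-poor alkynoate disfavours a C6 cation, O8 could reach C10 only through a four-membered ring, and −78 °C protects the Z alkene of the angelate.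

Step 12
Reactants: 21 ring A diol 6-O-angelate
Product: 22 1-O-silyl ether of 21
Conditions: TBSOTf (1.1 equiv), 2,6-lutidine, CH2Cl2, −78 °C
Reagents that add atoms: tert-butyldimethylsilyl triflate CC(C)(C)[Si](C)(C)OS(=O)(=O)C(F)(F)F
Why: Low-temperature silylation should distinguish the secondary equatorial 1-OH from the tertiary 4-OH; O1 must be capped because it would otherwise form a five-membered lactol with the later C8 aldehyde.

Step 13
Reactants: 22 1-O-silyl ether
Product: 23 α-tributylstannyl enoate (H7 cis to tin, C6 cis to CO2Me)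
Conditions: Bu3SnH (slow addition), Pd(PPh3)4 (3 mol %), THF, 0 °C
Reagents that add atoms: tributyltin hydride CCCC[SnH](CCCC)CCCC
Why: Palladium-catalysed hydrostannation of an alkynoate is a syn addition that puts tin on the α carbon C11 and hydrogen on C7; the trisubstituted angelate alkene does not react.

Step 14
Reactants: 23 α-stannyl enoate
Product: 24 α-iodo enoate (both silyl ethers in place)
Conditions: I2, CH2Cl2, 0 °C
Reagents that add atoms: iodine II
Why: Iododestannylation proceeds with retention of alkene geometry and gives the halide needed for cross-coupling.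

Step 15
Reactants: 24 α-iodo enoate
Product: 25 C8 primary alcohol
Conditions: CSA (0.1 equiv), MeOH/CH2Cl2, 0 °C
Reagents that add atoms: none
Why: Mild acid methanolysis should remove the unhindered primary silyl ether much faster than the neopentyl-type secondary one on O1.

Step 16
Reactants: 25 C8 primary alcohol
Product: 26 α-iodo enoate aldehyde
Conditions: Dess–Martin periodinane, NaHCO3, CH2Cl2, 0 °C to rt
Reagents that add atoms: none
Why: Buffered Dess–Martin oxidation gives the aldehyde under neutral conditions; C10 next to the new carbonyl chain is quaternary, so nothing can epimerise.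

Step 17
Reactants: 26 α-iodo enoate aldehyde; 27 2-(iodomethyl)-4,4,5,5-tetramethyl-1,3,2-dioxaborolane
Product: 29 2-methoxycarbonyl allylboronate aldehyde (C6 trans to CH2B), via borylmethylzinc iodide 28 (not isolated)
Conditions: 27, Zn dust (activated), THF, rt; then 26, Pd(PPh3)4 (5 mol %), THF, rt
Reagents that add atoms: none
Why: Zinc insertion into the C–I bond of 27 gives the borylmethylzinc reagent, whose Negishi coupling under zerovalent palladium catalysis retains the alkene geometry and tolerates aldehyde and esters; boron is chosen as the allyl metal because allylzinc, allylindium or allylchromium species would expel the C6 angelate by 1,4-elimination.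

Step 18
Reactants: 29 allylboronate aldehyde
Product: 31 trans-decalin 1-O-silyl ether, via pinacol borate 30 (not isolated)
Conditions: toluene, 60 °C; then pH 7 NaH2PO4/Na2HPO4 buffer, rt
Reagents that add atoms: none
Why: Intramolecular allylboration through a closed six-membered chair transition state: C6 (trans to CH2B) and the aldehyde chain C9 are both equatorial, so H7 and H8 become trans-diaxial on a chair ring B trans-fused to ring A, giving the 7β acrylate unit and the 8α hydroxyl, while allyl transposition restores the C11=C13 methylene; neutral hydrolysis of the borate avoids closure of O8 onto C12. Should 29 already close at room temperature in step 17, the two steps simply merge.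

Step 19
Reactants: 31 trans-decalin 1-O-silyl ether
Product: 32 target CNP0136844.1
Conditions: HF·pyridine, pyridine, THF, 0 °C to rt
Reagents that add atoms: none
Why: Buffered HF·pyridine should cleave the secondary silyl ether without lactonisation of O8 onto the ester, acyl migration or angelate isomerisation.

**Compound list**

1 | geranyl acetate | CC(=O)OC/C=C(C)/CCC=C(C)C | starting material
2 | (2E,6E)-8-hydroxy-3,7-dimethylocta-2,6-dien-1-yl acetate | CC(=O)OC/C=C(C)/CC/C=C(C)/CO | intermediate
3 | (2E,6E)-3,7-dimethyl-8-oxoocta-2,6-dien-1-yl acetate | CC(=O)OC/C=C(C)/CC/C=C(C)/C=O | intermediate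
4 | methyltriphenylphosphonium bromide | C[P+](c1ccccc1)(c1ccccc1)c1ccccc1.[Br-] | starting material
5 | methylenetriphenylphosphorane | C=P(c1ccccc1)(c1ccccc1)c1ccccc1 | intermediate
6 | (2E,6E)-3,7-dimethylnona-2,6,8-trien-1-yl acetate | CC(=O)OC/C=C(C)/CC/C=C(C)/C=C | intermediate
7 | 9-[(3E,7E)-9-acetoxy-3,7-dimethylnona-3,7-dien-1-yl]-9-borabicyclo[3.3.1]nonane | CC(=O)OC/C=C(C)/CC/C=C(C)/CCB1C2CCCC1CCC2 | intermediate
8 | (2E,6E)-9-hydroxy-3,7-dimethylnona-2,6-dien-1-yl acetate | CC(=O)OC/C=C(C)/CC/C=C(C)/CCO | intermediate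
9 | (2E,6E)-9-(tert-butyldimethylsilyloxy)-3,7-dimethylnona-2,6-dien-1-yl acetate | CC(=O)OC/C=C(C)/CC/C=C(C)/CCO[Si](C)(C)C(C)(C)C | intermediate
10 | (2E)-5-[(2R,3R)-3-[2-(tert-butyldimethylsilyloxy)ethyl]-3-methyloxiran-2-yl]-3-methylpent-2-en-1-yl acetate, the (1R,10R)-epoxide | CC(=O)OC/C=C(C)/CC[C@H]1O[C@]1(C)CCO[Si](C)(C)C(C)(C)C | intermediate
11 | (2E)-5-[(2R,3R)-3-[2-(tert-butyldimethylsilyloxy)ethyl]-3-methyloxiran-2-yl]-3-methylpent-2-en-1-ol | OC/C=C(C)/CC[C@H]1O[C@]1(C)CCO[Si](C)(C)C(C)(C)C | intermediate
12 | (2E)-5-[(2R,3R)-3-[2-(tert-butyldimethylsilyloxy)ethyl]-3-methyloxiran-2-yl]-3-methylpent-2-enal | O=C/C=C(C)/CC[C@H]1O[C@]1(C)CCO[Si](C)(C)C(C)(C)C | intermediate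
13 | methyl propiolate | C#CC(=O)OC | starting material
14 | methyl 3-(methylzincio)prop-2-ynoate | COC(=O)C#C[Zn]C | intermediate
15 | methyl (4R,5E)-4-hydroxy-6-methyl-8-[(2R,3R)-3-[2-(tert-butyldimethylsilyloxy)ethyl]-3-methyloxiran-2-yl]oct-5-en-2-ynoate, the (6R)-propargylic alcohol | COC(=O)C#C[C@H](O)/C=C(C)/CC[C@H]1O[C@]1(C)CCO[Si](C)(C)C(C)(C)C | intermediate
16 | angelic acid, (Z)-2-methylbut-2-enoic acid | OC(=O)/C(C)=C\C | starting material
17 | (Z)-2-methylbut-2-enoic 2,4,6-trichlorobenzoic anhydride | O=C(OC(=O)c1c(Cl)cc(Cl)cc1Cl)/C(C)=C\C | intermediate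
18 | methyl (4R,5E)-6-methyl-4-[(Z)-2-methylbut-2-enoyloxy]-8-[(2R,3R)-3-[2-(tert-butyldimethylsilyloxy)ethyl]-3-methyloxiran-2-yl]oct-5-en-2-ynoate, the acyclic epoxy angelate | COC(=O)C#C[C@H](OC(=O)/C(C)=C\C)/C=C(C)/CC[C@H]1O[C@]1(C)CCO[Si](C)(C)C(C)(C)C | intermediate
19 | 1,3-dioxan-2-ylium ion (O4, acyl carbon, O6, C6, C5, C4) trans-fused to ring A at C4–C5; 2-[(Z)-but-2-en-2-yl] on the cationic carbon, alkynoate equatorial on C6, 1β-oxygen, C14 and C15 β-axial, H5 α | COC(=O)C#C[C@@H]1OC(/C(C)=C\C)=[O+][C@]2(C)CC[C@@H](O)[C@](C)(CCO[Si](C)(C)C(C)(C)C)[C@@H]12 | intermediate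
20 | cyclic hemiorthoester (2-hydroxy-1,3-dioxane) from 19 and water, same ring stereochemistry, orthoester carbon undefined | COC(=O)C#C[C@@H]1OC(O)(/C(C)=C\C)O[C@]2(C)CC[C@@H](O)[C@](C)(CCO[Si](C)(C)C(C)(C)C)[C@@H]12 | intermediate
21 | ring A diol 6-O-angelate: cyclohexane with 1β-OH (equatorial), C10 bearing β-axial CH3 and equatorial CH2CH2OTBS, H5 α-axial, C4 bearing β-axial CH3 and α-equatorial OH, C5 carrying the (R)-CH(O-angeloyl)C≡C-CO2Me group | COC(=O)C#C[C@H](OC(=O)/C(C)=C\C)[C@@H]1[C@@](C)(CCO[Si](C)(C)C(C)(C)C)[C@H](O)CC[C@@]1(C)O | intermediate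
22 | 1-O-tert-butyldimethylsilyl ether of 21, 4-OH free | COC(=O)C#C[C@H](OC(=O)/C(C)=C\C)[C@@H]1[C@@](C)(CCO[Si](C)(C)C(C)(C)C)[C@H](O[Si](C)(C)C(C)(C)C)CC[C@@]1(C)O | intermediate
23 | α-tributylstannyl enoate from 22: C7H=C11(SnBu3)CO2Me with C6 cis to CO2Me | COC(=O)/C([Sn](CCCC)(CCCC)CCCC)=C\[C@H](OC(=O)/C(C)=C\C)[C@@H]1[C@@](C)(CCO[Si](C)(C)C(C)(C)C)[C@H](O[Si](C)(C)C(C)(C)C)CC[C@@]1(C)O | intermediate
24 | α-iodo enoate: C7H=C11(I)CO2Me with C6 cis to CO2Me, both silyl ethers in place | COC(=O)/C(I)=C\[C@H](OC(=O)/C(C)=C\C)[C@@H]1[C@@](C)(CCO[Si](C)(C)C(C)(C)C)[C@H](O[Si](C)(C)C(C)(C)C)CC[C@@]1(C)O | intermediate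
25 | α-iodo enoate with free C8 primary alcohol, 1-O-silyl ether kept | COC(=O)/C(I)=C\[C@H](OC(=O)/C(C)=C\C)[C@@H]1[C@@](C)(CCO)[C@H](O[Si](C)(C)C(C)(C)C)CC[C@@]1(C)O | intermediate
26 | α-iodo enoate aldehyde (C8 aldehyde, C6 cis to CO2Me) | COC(=O)/C(I)=C\[C@H](OC(=O)/C(C)=C\C)[C@@H]1[C@@](C)(CC=O)[C@H](O[Si](C)(C)C(C)(C)C)CC[C@@]1(C)O | intermediate
27 | 2-(iodomethyl)-4,4,5,5-tetramethyl-1,3,2-dioxaborolane | ICB1OC(C)(C)C(C)(C)O1 | starting material
28 | [(4,4,5,5-tetramethyl-1,3,2-dioxaborolan-2-yl)methyl]zinc iodide | I[Zn]CB1OC(C)(C)C(C)(C)O1 | intermediate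
29 | 2-methoxycarbonyl allylboronate aldehyde: C7H=C11(CO2Me)CH2Bpin with C6 cis to CO2Me and trans to CH2B | COC(=O)/C(CB2OC(C)(C)C(C)(C)O2)=C\[C@H](OC(=O)/C(C)=C\C)[C@@H]1[C@@](C)(CC=O)[C@H](O[Si](C)(C)C(C)(C)C)CC[C@@]1(C)O | intermediate
30 | 8-O-pinacolboryl borate of 31 | C=C(C(=O)OC)[C@H]1[C@H](OC(=O)/C(C)=C\C)[C@@H]2[C@@](C)(C[C@@H]1OB3OC(C)(C)C(C)(C)O3)[C@H](O[Si](C)(C)C(C)(C)C)CC[C@@]2(C)O | intermediate
31 | methyl 6α-angeloyloxy-1β-(tert-butyldimethylsilyloxy)-4α,8α-dihydroxy-5α,7αH-eudesm-11(13)-en-12-oate | C=C(C(=O)OC)[C@H]1[C@H](OC(=O)/C(C)=C\C)[C@@H]2[C@@](C)(C[C@@H]1O)[C@H](O[Si](C)(C)C(C)(C)C)CC[C@@]2(C)O | intermediate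
32 | methyl 6α-angeloyloxy-1β,4α,8α-trihydroxy-5α,7αH-eudesm-11(13)-en-12-oate (CNP0136844.1) | C=C(C(=O)OC)[C@H]1[C@H](OC(=O)/C(C)=C\C)[C@@H]2[C@@](C)(C[C@@H]1O)[C@H](O)CC[C@@]2(C)O | target

**Totals**

Total step count: 19.
Longest linear sequence: 19 steps (1 to 32).

**Steps most likely to fail**

Step 11 (the proposed step). What may go wrong: the C4 cation loses a proton, or is taken by the aluminium alkoxide on C1 to give a bridged ether, before the ester carbonyl captures it. The opened epoxide may also rearrange to a ketone before the alkene engages, or chloride may open the acyloxonium ion. The fallback uses known chemistry, sets out from 10 and comes back at 22. Compound 10 is cyclised with SnCl4 or ZrCl4 in CH2Cl2 at low temperature, the established Lewis-acid cyclisation of epoxygeranyl esters that ends in proton loss, to the exocyclic-methylene hydroxy acetate F1, with C1, C10 and C5 set as in the main route. TBSOTf and 2,6-lutidine give the bis-silyl ether F2. mCPBA (NaHCO3, CH2Cl2, 0 °C) should epoxidise the C4=C15 methylene from the equatorial side, away from the axial C14 methyl, to the spiro-oxirane F3. LiAlH4 in THF opens the oxirane at its CH2 carbon and removes the acetate, giving the 4,6-diol F4 with equatorial 4-OH and axial C15. TEMPO with PhI(OAc)2 oxidises only the primary hydroxyl, to the β-hydroxy aldehyde F5. Addition of 13 with Me2Zn and the matching ProPhenol antipode, helped by the zinc chelate between O4 and the aldehyde oxygen in which the axial C15 methyl blocks one face, should give the propargylic diol F6. Yamaguchi angeloylation with 17 at the secondary propargylic hydroxyl returns to 22.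

Step 18. What may go wrong: the borate oxygen on C8 closes onto the methyl ester (lactonisation), the angelate is lost by 1,4-elimination on heating, or a boat-like transition state erodes the selectivity at C7 and C8. The fallback sets out from 26 and comes back at 31. Negishi coupling of 26 with Me3SiCH2ZnCl (Pd(PPh3)4, THF) gives the 2-methoxycarbonyl allylsilane aldehyde F7. An intramolecular Hosomi–Sakurai reaction (BF3·OEt2, CH2Cl2, −78 °C, aqueous NaHCO3 quench) then closes the C7–C8 bond through an open transition state, at a temperature where the 8-hydroxyl does not lactonise. Chair-like closure of ring B with equatorial substituents should again favour 31.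

Step 10. What may go wrong: Z to E isomerisation of the angeloyl group during activation, and amine-induced redox isomerisation of the γ-hydroxy alkynoate. The fallback sets out from 15 and comes back at 18. Compound 15 is esterified with 2-[bis(2,2,2-trifluoroethoxy)phosphoryl]propanoic acid (DCC, DMAP cat., CH2Cl2, 0 °C) to the phosphonopropionate F8. A Still–Gennari olefination with acetaldehyde (KN(SiMe3)2, 18-crown-6, THF, −78 °C) then builds the Z-2-methylbut-2-enoate on the substrate under kinetic control, so no preformed angeloyl donor is exposed to isomerising conditions.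

**Further compounds**

F1 | step 11 | exocyclic-methylene hydroxy acetate: ring A with C4=C15 methylene, 1β-OH, C10 with β-axial CH3 and CH2CH2OTBS, C5 carrying CH2OAc | CC(=O)OC[C@H]1C(=C)CC[C@@H](O)[C@]1(C)CCO[Si](C)(C)C(C)(C)C
F2 | step 11 | 1-O-tert-butyldimethylsilyl ether of F1 | CC(=O)OC[C@H]1C(=C)CC[C@@H](O[Si](C)(C)C(C)(C)C)[C@]1(C)CCO[Si](C)(C)C(C)(C)C
F3 | step 11 | spiro-oxirane at C4 with α-equatorial oxygen and β-axial CH2 | CC(=O)OC[C@H]1[C@@]2(CO2)CC[C@@H](O[Si](C)(C)C(C)(C)C)[C@]1(C)CCO[Si](C)(C)C(C)(C)C
F4 | step 11 | 4,6-diol: C6 primary alcohol, 4α-OH, 4β-CH3 | OC[C@H]1[C@](C)(O)CC[C@@H](O[Si](C)(C)C(C)(C)C)[C@]1(C)CCO[Si](C)(C)C(C)(C)C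
F5 | step 11 | β-hydroxy aldehyde (C6 aldehyde, 4α-OH) | O=C[C@H]1[C@](C)(O)CC[C@@H](O[Si](C)(C)C(C)(C)C)[C@]1(C)CCO[Si](C)(C)C(C)(C)C
F6 | step 11 | (6R)-propargylic diol, 22 without the angeloyl group | COC(=O)C#C[C@H](O)[C@@H]1[C@@](C)(CCO[Si](C)(C)C(C)(C)C)[C@H](O[Si](C)(C)C(C)(C)C)CC[C@@]1(C)O
F7 | step 18 | 2-methoxycarbonyl allylsilane aldehyde: C7H=C11(CO2Me)CH2SiMe3 with C6 cis to CO2Me | COC(=O)/C(C[Si](C)(C)C)=C\[C@H](OC(=O)/C(C)=C\C)[C@@H]1[C@@](C)(CC=O)[C@H](O[Si](C)(C)C(C)(C)C)CC[C@@]1(C)O
F8 | step 10 | 6-O-[2-[bis(2,2,2-trifluoroethoxy)phosphoryl]propanoyl] ester of 15 | COC(=O)C#C[C@H](OC(=O)C(C)P(=O)(OCC(F)(F)F)OCC(F)(F)F)/C=C(C)/CC[C@H]1O[C@]1(C)CCO[Si](C)(C)C(C)(C)C
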